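The heptane chain is cut at C1=C2 and C6=C7: C2–C6, carrying the syn C3 and C5 oxygens, is the five-membered ring of cis-cyclopent-4-ene-1,3-diol, and because the guaiacyl and syringyl ends differ by one methoxy group the core is a desymmetrised meso unit. A chiral Mo alkylidene opens the meso silylene-bridged bicycle (cyclopentene ring bridged by O–Si–O) with O-benzyl-4-vinylguaiacol in one operation, fixing the absolute configuration at C3 and C5 and leaving a styryl end and a vinyl end. The precursor is meso 3,3-di-tert-butyl-2,4-dioxa-3-silabicyclo[3.2.1]oct-6-ene; B-alkyl Suzuki coupling, hydrogenation and desilylation finish the target.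

Key step: step 4

Remark (numbering): C1 of the heptane is the benzylic carbon on the 4-hydroxy-3-methoxyphenyl side; with this numbering the target is the (3S,5R) syn diol.

Assumption (sense of induction): the face preference of the chiral Mo diolate on this new bicycle cannot be assigned in advance. The route is written for the catalyst antipode that gives (4R,6S)-8; both antipodes of the biphenolate are available, and the configuration is to be checked on 8 before scale-up.

Remark (starting material): 4-benzyloxy-3-methoxybenzaldehyde is taken as a catalogue material, which saves the benzylation of vanillin.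

Step 1
Reactants: 1 cis-cyclopent-4-ene-1,3-diol (meso); 2 di-tert-butylsilyl bis(trifluoromethanesulfonate)
Product: 3 meso-3,3-di-tert-butyl-2,4-dioxa-3-silabicyclo[3.2.1]oct-6-ene
Conditions: 2 (1.05 equiv, slow addition), 2,6-lutidine (2.5 equiv), CH2Cl2 (0.02 M), 0 °C to rt
Reagents that add atoms: none
Why: Silylene protection of a 1,3-diol, in which the first Si–O bond forms by triflate displacement and the second closes intramolecularly across the two cis oxygens (the long Si–O bonds accommodate the bridge, high dilution favours the monomer), with no stereocentre touched so the product stays meso.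

Step 2
Reactants: 4 4-benzyloxy-3-methoxybenzaldehyde
Product: 5 1-benzyloxy-4-ethenyl-2-methoxybenzene (4-benzyloxy-3-methoxystyrene)
Conditions: Ph3PCH3Br (1.3 equiv), KOtBu (1.25 equiv), THF, 0 °C to rt; product filtered through alumina to remove aldehyde and phosphine oxide
Reagents that add atoms: methyltriphenylphosphonium bromide, C[P+](c1ccccc1)(c1ccccc1)c1ccccc1.[Br-]
Why: Wittig methylenation of an aromatic aldehyde with the non-stabilised ylide, to which the benzyl and methyl ethers are inert.

Step 3
Reactants: 6 4-bromo-2,6-dimethoxyphenol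
Product: 7 2-benzyloxy-5-bromo-1,3-dimethoxybenzene
Conditions: BnBr (1.1 equiv), K2CO3 (1.5 equiv), DMF, rt to 50 °C
Reagents that add atoms: benzyl bromide, BrCc1ccccc1
Why: Williamson ether synthesis, the phenoxide displacing bromide from benzyl bromide by SN2 while the aryl bromide is untouched.

Step 4
Reactants: 3 meso-3,3-di-tert-butyl-2,4-dioxa-3-silabicyclo[3.2.1]oct-6-ene; 5 1-benzyloxy-4-ethenyl-2-methoxybenzene
Product: 8 (4R,6S)-4-[(E)-2-(4-benzyloxy-3-methoxyphenyl)ethenyl]-2,2-di-tert-butyl-6-ethenyl-1,3,2-dioxasilinane (cis)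
Conditions: 5 (4 equiv), Mo(=N-2,6-iPr2C6H3)(=CHCMe2Ph)(3,3'-di-tert-butyl-5,5',6,6'-tetramethylbiphenyl-2,2'-diolate) (5 mol %, antipode as assumed above), C6H6, 22 °C, N2
Reagents that add atoms: none
Why: The chiral Mo benzylidene formed from 5 adds to the strained C6=C7 alkene of 3 by [2+2] cycloaddition from the face syn to the CH2 bridge, and cycloreversion of the metallacyclobutane opens the cyclopentene ring irreversibly, placing ArCH= on one alkene carbon (target C2) and Mo= on the other (target C6); a second molecule of 5 caps that alkylidene as the C6=C7 vinyl group and regenerates the benzylidene, so the net process is a 1:1 addition with no co-product. The closest known reaction type is Mo- or Ru-catalysed asymmetric ring-opening/cross-metathesis of meso norbornenes and hetero-bridged bicyclo[3.2.1]oct-6-enes with styrenes. No ring is closed. Both stereocentres already exist in 3 with the cis relationship locked by the O–Si–O bridge, so the syn diol is inherited and only the absolute configuration is set, by the biphenolate ligand choosing which enantiotopic alkene carbon receives the benzylidene. The step needs ring-opening/cross-metathesis to outrun ring-opening oligomerisation and secondary metathesis of the new vinyl group; the excess of 5 secures the first and the siloxy-bearing allylic carbon next to the vinyl group secures the second. The E geometry expected from Mo diolates is of no consequence, because this alkene is hydrogenated in step 6.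

Step 5
Reactants: 8 (4R,6S)-4-[(E)-2-(4-benzyloxy-3-methoxyphenyl)ethenyl]-2,2-di-tert-butyl-6-ethenyl-1,3,2-dioxasilinane; 7 2-benzyloxy-5-bromo-1,3-dimethoxybenzene
Product: 10 (4R,6R)-4-[(E)-2-(4-benzyloxy-3-methoxyphenyl)ethenyl]-6-[2-(4-benzyloxy-3,5-dimethoxyphenyl)ethyl]-2,2-di-tert-butyl-1,3,2-dioxasilinane, via 9-{2-[(4R,6R)-6-[(E)-2-(4-benzyloxy-3-methoxyphenyl)ethenyl]-2,2-di-tert-butyl-1,3,2-dioxasilinan-4-yl]ethyl}-9-borabicyclo[3.3.1]nonane 9 (not isolated)
Conditions: 9-BBN (0.5 M in THF, 1.3 equiv), THF, 0 °C to rt; then 7 (1.2 equiv), Pd(OAc)2 (3 mol %), SPhos (6 mol %), K3PO4·H2O (3 equiv), THF, 60 °C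
Reagents that add atoms: none
Why: Anti-Markovnikov hydroboration with 9-BBN is selective for the monosubstituted vinyl group over the 1,2-disubstituted aryl-conjugated alkene, and the primary B-alkyl-9-BBN then undergoes B-alkyl Suzuki–Miyaura coupling with the aryl bromide (SPhos for oxidative addition into the electron-rich ring), with the stereocentres not involved and the silylene tolerant of the phosphate base.

Step 6
Reactants: 10 (4R,6R)-4-[(E)-2-(4-benzyloxy-3-methoxyphenyl)ethenyl]-6-[2-(4-benzyloxy-3,5-dimethoxyphenyl)ethyl]-2,2-di-tert-butyl-1,3,2-dioxasilinane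
Product: 11 (4S,6R)-2,2-di-tert-butyl-4-[2-(4-hydroxy-3-methoxyphenyl)ethyl]-6-[2-(4-hydroxy-3,5-dimethoxyphenyl)ethyl]-1,3,2-dioxasilinane
Conditions: H2 (1 atm), 10% Pd/C, EtOAc–EtOH, rt
Reagents that add atoms: none
Why: Heterogeneous catalytic hydrogenation saturates the C1=C2 styryl bond and hydrogenolyses both aryl benzyl ethers in one operation, while the silylene (which also restrains allylic C–O cleavage), the aryl methyl ethers and both stereocentres are left unchanged.

Step 7
Reactants: 11 (4S,6R)-2,2-di-tert-butyl-4-[2-(4-hydroxy-3-methoxyphenyl)ethyl]-6-[2-(4-hydroxy-3,5-dimethoxyphenyl)ethyl]-1,3,2-dioxasilinane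
Product: 12 (3S,5R)-7-(4-hydroxy-3,5-dimethoxyphenyl)-1-(4-hydroxy-3-methoxyphenyl)heptane-3,5-diol
Conditions: HF·pyridine, pyridine–THF, 0 °C to rt; aq. NaHCO3 work-up
Reagents that add atoms: none
Why: Fluoride-mediated cleavage of the di-tert-butylsilylene (Si–F bond formation) under buffered conditions should release the syn 1,3-diol without touching the C–O stereocentres, the phenols or the methyl ethers.

Compound list
1 | cis-cyclopent-4-ene-1,3-diol, (1R,3S), meso | O[C@H]1C[C@@H](O)C=C1 | starting material
2 | di-tert-butylsilyl bis(trifluoromethanesulfonate) | CC(C)(C)[Si](OS(=O)(=O)C(F)(F)F)(OS(=O)(=O)C(F)(F)F)C(C)(C)C | starting material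
3 | (1R,5S)-3,3-di-tert-butyl-2,4-dioxa-3-silabicyclo[3.2.1]oct-6-ene, meso | C1=C[C@H]2C[C@@H]1O[Si](C(C)(C)C)(C(C)(C)C)O2 | intermediate
4 | 4-benzyloxy-3-methoxybenzaldehyde | COc1cc(C=O)ccc1OCc1ccccc1 | starting material
5 | 1-benzyloxy-4-ethenyl-2-methoxybenzene | COc1cc(C=C)ccc1OCc1ccccc1 | intermediate
6 | 4-bromo-2,6-dimethoxyphenol | COc1cc(Br)cc(OC)c1O | starting material
7 | 2-benzyloxy-5-bromo-1,3-dimethoxybenzene | COc1cc(Br)cc(OC)c1OCc1ccccc1 | intermediate
8 | (4R,6S)-4-[(E)-2-(4-benzyloxy-3-methoxyphenyl)ethenyl]-2,2-di-tert-butyl-6-ethenyl-1,3,2-dioxasilinane | COc1cc(/C=C/[C@H]2C[C@@H](C=C)O[Si](C(C)(C)C)(C(C)(C)C)O2)ccc1OCc1ccccc1 | intermediate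
9 | 9-{2-[(4R,6R)-6-[(E)-2-(4-benzyloxy-3-methoxyphenyl)ethenyl]-2,2-di-tert-butyl-1,3,2-dioxasilinan-4-yl]ethyl}-9-borabicyclo[3.3.1]nonane | COc1cc(/C=C/[C@H]2C[C@@H](CCB3C4CCCC3CCC4)O[Si](C(C)(C)C)(C(C)(C)C)O2)ccc1OCc1ccccc1 | intermediate
10 | (4R,6R)-4-[(E)-2-(4-benzyloxy-3-methoxyphenyl)ethenyl]-6-[2-(4-benzyloxy-3,5-dimethoxyphenyl)ethyl]-2,2-di-tert-butyl-1,3,2-dioxasilinane | COc1cc(/C=C/[C@H]2C[C@@H](CCc3cc(OC)c(OCc4ccccc4)c(OC)c3)O[Si](C(C)(C)C)(C(C)(C)C)O2)ccc1OCc1ccccc1 | intermediate
11 | (4S,6R)-2,2-di-tert-butyl-4-[2-(4-hydroxy-3-methoxyphenyl)ethyl]-6-[2-(4-hydroxy-3,5-dimethoxyphenyl)ethyl]-1,3,2-dioxasilinane | COc1cc(CC[C@H]2C[C@@H](CCc3cc(OC)c(O)c(OC)c3)O[Si](C(C)(C)C)(C(C)(C)C)O2)ccc1O | intermediate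
12 | (3S,5R)-7-(4-hydroxy-3,5-dimethoxyphenyl)-1-(4-hydroxy-3-methoxyphenyl)heptane-3,5-diol | COc1cc(CC[C@H](O)C[C@H](O)CCc2cc(OC)c(O)c(OC)c2)ccc1O | target

Total step count: 7. Longest linear sequence: 5 steps (1 → 3 → 8 → 10 → 11 → 12; steps 1, 4, 5, 6, 7).

Steps most likely to fail

Step 4. The chiral alkylidene may discriminate poorly between the two enantiotopic alkene carbons, or ring-opening oligomerisation and secondary metathesis of the vinyl terminus may outrun the single cross-metathesis. The fallback sets out from 4 and 7 and comes back at 12, using an aldol/syn-reduction sequence. Claisen–Schmidt condensation of 4 with acetone (aq. NaOH) should give (E)-4-(4-benzyloxy-3-methoxyphenyl)but-3-en-2-one F1. Heck arylation of allyl alcohol with 7 under Jeffery conditions (Pd(OAc)2, Bu4NCl, NaHCO3, DMF) should give 3-(4-benzyloxy-3,5-dimethoxyphenyl)propanal F2. A Paterson boron aldol of the Ipc2B enolate of F1 (Ipc2BCl, Et3N, Et2O; the antipode that attacks the Si face of the aldehyde; non-oxidative work-up) with F2 should give (1E,5R)-1-(4-benzyloxy-3-methoxyphenyl)-7-(4-benzyloxy-3,5-dimethoxyphenyl)-5-hydroxyhept-1-en-3-one F3. Narasaka–Prasad reduction (Et2BOMe, NaBH4, THF–MeOH, −78 °C) should then give the syn diol (1E,3R,5R)-1-(4-benzyloxy-3-methoxyphenyl)-7-(4-benzyloxy-3,5-dimethoxyphenyl)hept-1-ene-3,5-diol F4. Hydrogenation over Pd/C saturates the alkene and removes both benzyl groups to give 12 directly.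

Step 1. Intermolecular silylation may outrun closure of the bridge, so that oligomeric silyl ethers form instead of the bicycle. The fallback sets out from 1 and comes back at 3 by a stepwise closure. Monosilylation with di-tert-butylchlorosilane (imidazole, DMF) should give rac-(1R,4S)-4-[(di-tert-butylsilyl)oxy]cyclopent-2-en-1-ol F5. Its remaining hydroxyl is then closed onto silicon by alkoxide-catalysed intramolecular dehydrogenative Si–O coupling (cat. KOtBu, THF, high dilution, loss of H2) to give 3. Ring closure is then the only Si–O bond-forming event available to the hindered Si–H group.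

Step 5. Slow oxidative addition into the electron-rich aryl bromide may let protodeboronation or β-hydride elimination of the alkyl–palladium species compete, and the basic medium may erode the silylene. The fallback sets out from 8 and 7 and comes back at 11, replacing the hydroboration/coupling by an arylation of the alkene. Mizoroki–Heck reaction of the vinyl group of 8 with 7 (Pd2(dba)3, P(t-Bu)3, Cy2NMe, dioxane, 80 °C) should give (4R,6S)-4-[(E)-2-(4-benzyloxy-3-methoxyphenyl)ethenyl]-6-[(E)-2-(4-benzyloxy-3,5-dimethoxyphenyl)ethenyl]-2,2-di-tert-butyl-1,3,2-dioxasilinane F6. The hydrogenation conditions of step 6 then saturate both alkenes and remove both benzyl groups to give 11.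

Further compounds
F1 | step 4 | (E)-4-(4-benzyloxy-3-methoxyphenyl)but-3-en-2-one | COc1cc(/C=C/C(C)=O)ccc1OCc1ccccc1
F2 | step 4 | 3-(4-benzyloxy-3,5-dimethoxyphenyl)propanal | COc1cc(CCC=O)cc(OC)c1OCc1ccccc1
F3 | step 4 | (1E,5R)-1-(4-benzyloxy-3-methoxyphenyl)-7-(4-benzyloxy-3,5-dimethoxyphenyl)-5-hydroxyhept-1-en-3-one | COc1cc(/C=C/C(=O)C[C@H](O)CCc2cc(OC)c(OCc3ccccc3)c(OC)c2)ccc1OCc1ccccc1
F4 | step 4 | (1E,3R,5R)-1-(4-benzyloxy-3-methoxyphenyl)-7-(4-benzyloxy-3,5-dimethoxyphenyl)hept-1-ene-3,5-diol | COc1cc(/C=C/[C@H](O)C[C@H](O)CCc2cc(OC)c(OCc3ccccc3)c(OC)c2)ccc1OCc1ccccc1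
F5 | step 1 | rac-(1R,4S)-4-[(di-tert-butylsilyl)oxy]cyclopent-2-en-1-ol | O[C@H]1C[C@@H](O[SiH](C(C)(C)C)C(C)(C)C)C=C1
F6 | step 5 | (4R,6S)-4-[(E)-2-(4-benzyloxy-3-methoxyphenyl)ethenyl]-6-[(E)-2-(4-benzyloxy-3,5-dimethoxyphenyl)ethenyl]-2,2-di-tert-butyl-1,3,2-dioxasilinane | COc1cc(/C=C/[C@H]2C[C@@H](/C=C/c3cc(OC)c(OCc4ccccc4)c(OC)c3)O[Si](C(C)(C)C)(C(C)(C)C)O2)ccc1OCc1ccccc1
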